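**Retrosynthetic overview**

1. Target ⇐ its ring-fusion alkene (C=C shared by pyran ring A and the carbocycle): ionic hydrogenation from the exo face of the bridged framework sets both ring-fusion CH centres.
2. Ring-fusion alkene ⇐ a 2,2,4-trimethyl-2H-pyranoquinolone (C,C-bis-nucleophile) + a 3-(3-oxobutenyl)-4-hydroxyquinolone (bis-electrophile, reacting as its pyrylium ion): chiral-acid (3+3) annulation that closes bridging pyran ring B and carbocycle C in one operation and sets the two bridgehead centres.
3. Trimethylpyranoquinolone ⇐ chromanone (MeMgBr, then dehydration) ⇐ 4-hydroxy-1-methylquinolin-2-one + 3-methylbut-2-enoic acid (ring A).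
4. Oxobutenyl quinolone ⇐ 4-hydroxy-1-methylquinolin-2-one + (E)-4-methoxybut-3-en-2-one.
5. Ring order: pyran A (step 1); pyran B and carbocycle C together, then the last two stereocentres, in step 4; no protecting groups.

**Notation and assumptions**

- Atom labels: C-a = the O–C(CH3)2 carbon of pyran ring A. Carbocycle C = C-b (CH bonded to C-a), C-c (CH bonded to C-3 of quinolone A), C-d (CH2), C-e (C(CH3)–O), C-g (CH2), C-f (CH bonded to C-3 of quinolone B). Pyran ring B = 4-O of quinolone B, C-e, C-g, C-f and C-3/C-4 of quinolone B.
- Read from the target SMILES: C-b S, C-c S, C-e S, C-f R; the hydrogens on C-b, C-c and C-f are all cis.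
- Assumption: the (R)-configured acid in step 4 gives the C-f R series; if the sense of induction proves opposite, its enantiomer is used.
- Assumption: the quinolone, the acid, the Grignard reagent and the methoxy-enone are bought.

**Route**

Step 1
Reactants: 1 4-hydroxy-1-methylquinolin-2(1H)-one; 2 3-methylbut-2-enoic acid
Product: 4 2,2,6-trimethyl-2,3-dihydro-4H-pyrano[3,2-c]quinoline-4,5(6H)-dione, via C-acyl quinolone 3 (not isolated)
Conditions: Eaton's reagent (P2O5 in MeSO3H), 70 °C
Reagents that add atoms: none
Why: Friedel–Crafts acylation at the nucleophilic C-3 of the quinolone gives 3, whose 4-OH closes onto the β,β-dimethyl enone by intramolecular oxa-Michael addition (the chromanone annulation known for phenols); no stereocentre is formed.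

Step 2
Reactants: 4 2,2,6-trimethyl-2,3-dihydro-4H-pyrano[3,2-c]quinoline-4,5(6H)-dione
Product: 7 2,2,4,6-tetramethyl-2,6-dihydro-5H-pyrano[3,2-c]quinolin-5-one, via tertiary alcohol 6 (not isolated)
Conditions: MeMgBr (2.5 equiv.), THF, −20 to 0 °C; aq. NH4Cl; then TsOH·H2O (5 mol%), toluene, 60 °C
Reagents that add atoms: 5 methylmagnesium bromide, C[Mg]Br
Why: Grignard 1,2-addition to the ketone (the N-methyl lactam carbonyl is inert at 0 °C) followed by acid-catalysed E1 dehydration to the conjugated endocyclic alkene; the stereocentre of racemic 6 is erased and the new methyl is the future C-d.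

Step 3
Reactants: 1 4-hydroxy-1-methylquinolin-2(1H)-one; 8 (3E)-4-methoxybut-3-en-2-one
Product: 9 4-hydroxy-1-methyl-3-[(1E)-3-oxobut-1-en-1-yl]quinolin-2(1H)-one
Conditions: 8 (1.3 equiv.), pyridinium p-toluenesulfonate (10 mol%), MeCN, 50 °C
Reagents that add atoms: none
Why: conjugate addition of C-3 of the quinolone to the vinylogous ester and loss of methanol (addition–elimination) gives the E-enone, the thermodynamic isomer; no stereocentre is formed.

Step 4
Reactants: 7 2,2,4,6-tetramethyl-2,6-dihydro-5H-pyrano[3,2-c]quinolin-5-one; 9 4-hydroxy-1-methyl-3-[(1E)-3-oxobut-1-en-1-yl]quinolin-2(1H)-one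
Product: 13 all-cis heptacyclic target (C-b S; C-c S; C-e S; C-f R), via pyrylium ion 10 (not isolated), via 4H-pyran adduct 11 (not isolated), via ring-fusion alkene 12 (not isolated)
Conditions: (R)-3,3'-bis(2,4,6-triisopropylphenyl)-1,1'-binaphthyl-2,2'-diyl N-(trifluoromethanesulfonyl)phosphoramide (10 mol%), 5 Å molecular sieves, toluene, −20 to 40 °C; then CH2Cl2, Et3SiH (3 equiv.), CF3CO2H (5 equiv.), −20 to 0 °C
Reagents that add atoms: none
Why: Proposed new method: the chiral acid converts hydroxy-enone 9 (after acid-mediated E to Z isomerisation and cyclisation) into the flavylium-type 2-methylpyrylium ion 10 paired with the chiral phosphoramide anion; C-3 of dienol ether 7 (C-b) adds to C-4 of 10 (C-f) inside the ion pair, where the anion selects the face and sets C-f as R, and proton loss gives 11; protonation of the enol ether of 11 gives the C-e oxocarbenium ion, which is attacked by the exocyclic-methylene tautomer of the pyran A unit (C-d) on the only face the tether can reach, so carbocycle C closes with C-e (S) dictated by C-f, and loss of the C-b proton gives 12; Et3SiH/CF3CO2H then protonates C-b and delivers hydride to the resulting C-c cation, both from the exo face away from the quinolone B bridge, giving the all-cis C-b S, C-c S product; the closest known chemistry is the Michael addition/bicycloketalisation of 2-hydroxychalcones with 1,3-bis-nucleophiles through flavylium ions (2,8-dioxabicyclo[3.3.1]nonanes), chiral-anion-controlled additions to benzopyrylium ions, Robinson-type (3+3) annulation of enol ethers with enones, and ionic hydrogenation of 2H-chromenes.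

**Compound list**

1 | 4-hydroxy-1-methylquinolin-2(1H)-one | Cn1c(=O)cc(O)c2ccccc12 | starting material
2 | 3-methylbut-2-enoic acid | CC(C)=CC(=O)O | starting material
3 | 4-hydroxy-1-methyl-3-(3-methylbut-2-enoyl)quinolin-2(1H)-one (not isolated) | CC(C)=CC(=O)c1c(O)c2ccccc2n(C)c1=O | intermediate
4 | 2,2,6-trimethyl-2,3-dihydro-4H-pyrano[3,2-c]quinoline-4,5(6H)-dione | CC1(C)CC(=O)c2c(O1)c1ccccc1n(C)c2=O | intermediate
5 | methylmagnesium bromide | C[Mg]Br | starting material
6 | 4-hydroxy-2,2,4,6-tetramethyl-2,3,4,6-tetrahydro-5H-pyrano[3,2-c]quinolin-5-one (racemic, not isolated) | CC1(C)CC(C)(O)c2c(O1)c1ccccc1n(C)c2=O | intermediate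
7 | 2,2,4,6-tetramethyl-2,6-dihydro-5H-pyrano[3,2-c]quinolin-5-one | CC1=CC(C)(C)Oc2c1c(=O)n(C)c1ccccc21 | intermediate
8 | (3E)-4-methoxybut-3-en-2-one | CO/C=C/C(C)=O | starting material
9 | 4-hydroxy-1-methyl-3-[(1E)-3-oxobut-1-en-1-yl]quinolin-2(1H)-one | CC(=O)/C=C/c1c(O)c2ccccc2n(C)c1=O | intermediate
10 | 2,6-dimethyl-5-oxo-5,6-dihydropyrano[3,2-c]quinolin-1-ium, paired with the chiral phosphoramide anion (not isolated) | Cc1ccc2c([o+]1)c1ccccc1n(C)c2=O | intermediate
11 | (4R)-2,6-dimethyl-4-(2,2,4,6-tetramethyl-5-oxo-5,6-dihydro-2H-pyrano[3,2-c]quinolin-3-yl)-4H-pyrano[3,2-c]quinolin-5(6H)-one (not isolated) | CC1=C[C@H](C2=C(C)c3c(OC2(C)C)c2ccccc2n(C)c3=O)c2c(O1)c1ccccc1n(C)c2=O | intermediate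
12 | ring-fusion alkene: skeleton of 13 with a tetrasubstituted C-b=C-c double bond shared by pyran ring A and carbocycle C; C-e S, C-f R (not isolated) | Cn1c(=O)c2c(c3ccccc31)OC(C)(C)C1=C2C[C@]2(C)C[C@H]1c1c(c3ccccc3n(C)c1=O)O2 | intermediate
13 | target: N-methylquinolin-2-one A fused through C-3/C-4–O to 2,2-dimethyl-dihydropyran ring A (O, C-a, C-b, C-c), cis-fused at C-b/C-c to cyclohexane ring C; N-methylquinolin-2-one B bonded through C-3 to C-f and through its 4-O to C-e (bridging pyran ring B); C-b S, C-c S, C-e S, C-f R | Cn1c(=O)c2c(c3ccccc31)OC(C)(C)[C@H]1[C@@H]2C[C@]2(C)C[C@H]1c1c(c3ccccc3n(C)c1=O)O2 | target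

**Step count and risks**

Total step count: 4. Longest linear sequence: 3 (steps 1, 2 and 4; step 3 is a one-step branch).

Steps most likely to fail, most uncertain first:

Step 4 is the least certain. Open points are the level and sense of induction in the ion pair, which nucleophilic carbon of 7 reacts first, self-condensation of 7 or 10, and chemoselectivity of the in-flask reduction. The fallback builds carbocycle C by a different bond set and secures the enantiomer by separation. It sets out from 4 and 9: a Robinson annulation under acid (CF3SO3H 20 mol%, toluene, 60 °C; Michael addition of the enol of 4 to 9, then aldol condensation of the side-chain methyl ketone onto the chromanone carbonyl) gives the racemic tetracyclic cyclohexenone F1. MeMgBr/CeCl3 (THF, −78 °C) adds to the ring C ketone to give the tertiary allylic alcohol F2. TsOH·H2O (cat., toluene, 40 °C) ionises F2 and the hydroxyl of quinolone B closes the bridging ether at C-e, giving racemic 12. Preparative chromatography on a chiral phase separates 12 from its enantiomer F3. The fallback comes back to the route at 12, which is reduced under the second-stage conditions of step 4.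

Step 1 may give the isomeric lactone (C-alkylation at the tertiary carbon before acylation) or stop at O-acylation. The fallback sets out from 1: C-acetylation (AcOH, polyphosphoric acid, 100 °C) gives 3-acetyl-4-hydroxy-1-methylquinolin-2(1H)-one F4, and a Kabbe condensation with acetone (pyrrolidine, toluene, reflux; aldol condensation then oxa-Michael closure) gives the chromanone. It comes back to the route at 4.

Step 3 may run on to the 2:1 adduct (a second quinolone adding to 9) or give oligomers of the enone. The fallback sets out from 1: Reimer–Tiemann formylation (CHCl3, aq. NaOH, 60 °C) gives 4-hydroxy-1-methyl-2-oxo-1,2-dihydroquinoline-3-carbaldehyde F5, and an aldol condensation with acetone (pyrrolidine, AcOH, room temperature) gives the E-enone. It comes back to the route at 9.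

**Further compounds**

F1 | step 4 | racemic cyclohexenone: chromanone 4 annulated across its C-3/C-4 with a cyclohex-2-en-1-one (C-c=C-d H–C-e(=O)–C-g H2–C-f H–C-b H) carrying the 4-hydroxy-1-methyl-2-oxoquinolin-3-yl group on C-f | CC1(C)Oc2c(C3=CC(=O)CC(c4c(O)c5ccccc5n(C)c4=O)C13)c(=O)n(C)c3ccccc23
F2 | step 4 | racemic tertiary allylic alcohol: F1 with C-e as C(CH3)(OH) | CC1(C)Oc2c(C3=CC(C)(O)CC(c4c(O)c5ccccc5n(C)c4=O)C13)c(=O)n(C)c3ccccc23
F3 | step 4 | enantiomer of 12 (C-e R, C-f S) | Cn1c(=O)c2c(c3ccccc31)OC(C)(C)C1=C2C[C@@]2(C)C[C@@H]1c1c(c3ccccc3n(C)c1=O)O2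
F4 | step 1 | 3-acetyl-4-hydroxy-1-methylquinolin-2(1H)-one | CC(=O)c1c(O)c2ccccc2n(C)c1=O
F5 | step 3 | 4-hydroxy-1-methyl-2-oxo-1,2-dihydroquinoline-3-carbaldehyde | O=Cc1c(O)c2ccccc2n(C)c1=O
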